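## Retrosynthetic overview

1. The target comes from four-fold desilylation of its tetra-TBS ether, whose 4Z, 8Z and 14Z olefins arise together by Zn(Cu/Ag) semi-reduction of a 22-membered 4,8,14-triyne.
2. The macrolactone is the only ring formed (the arene is bought). It is closed last at C5–C6 by a ring-closing Pd/Cu sp–sp2 coupling of an open-chain C21 ester made from a C1–C5 ynenoic acid and a C6–C23 alcohol.
3. The C6–C23 alcohol comes from a Mukaiyama aldol (C20–C21) and 1,3-syn reduction, joining a C6–C20 chloroenyne methyl ketone with a C21–C23 aryl aldehyde (anti-crotylation of a 3-silyloxybenzaldehyde).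
4. The C6–C20 ketone comes from Sonogashira coupling C7–C8 (cis-dichloroethene), catalytic asymmetric propargylation C10–C11, and Sonogashira coupling C13–C14 with (Z)-3-iodo-2-methylallyl alcohol (anti-carbomagnesiation of propargyl alcohol sets 12Z).
5. The C14–C20 alkynyl ketone comes from a new nickel-hydride enantioselective hydroalkynylation of hex-5-en-2-one (C15–C16 bond, C16 stereocentre).

Assumption: locants C1–C23 are the macrolide numbering of the target (C1 lactone carbonyl, C21 lactone carbinol, C23 benzylic carbinol); the silyl groups of 1 and 34 are protecting groups; in step 2 the bis(oxazoline) antipode that gives 5R is used (checked against 5 from the fallback).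

## Route

Step 1
Reactants: 1 ethynyltri(propan-2-yl)silane
Product: 2 (bromoethynyl)tri(propan-2-yl)silane
Conditions: NBS, AgNO3 (10 mol%), acetone, rt
Reagents that add atoms: N-bromosuccinimide, O=C1CCC(=O)N1Br
Why: Silver-catalysed electrophilic bromination of the terminal alkyne gives the stable bromoalkyne used as alkynyl electrophile.

Step 2
Reactants: 3 hex-5-en-2-one; 2 (bromoethynyl)tri(propan-2-yl)silane
Product: 4 (5R)-5-methyl-7-[tri(propan-2-yl)silyl]hept-6-yn-2-one
Conditions: NiBr2·DME (10 mol%), chiral bis(oxazoline) Bn-BOX (12 mol%), (EtO)2MeSiH, KF, DMA/THF, 0 °C → rt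
Reagents that add atoms: none
Why: Proposed new method: a nickel-hydride-catalysed, ketone-directed, enantioselective Markovnikov hydroalkynylation of an unactivated terminal alkene, in which the ligated Ni–H (from the divalent nickel salt, hydrosilane and fluoride) binds the C19 carbonyl, inserts the alkene to give the secondary alkylnickel as a six-membered O-chelate (this fixes nickel at C16, disfavours chain walking and lets the ligand choose the alkene face, setting C16 as R) and then captures bromoalkyne 2 by oxidative addition and C(sp3)–C(sp) reductive elimination; the closest known reaction type is the NiH-catalysed enantioselective hydroalkynylation of alkenyl amides and enamides with the same bromoalkyne, where an amide and not a ketone is the chelating group.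

Step 3
Reactants: 4 (5R)-5-methyl-7-[tri(propan-2-yl)silyl]hept-6-yn-2-one
Product: 5 (5R)-5-methylhept-6-yn-2-one
Conditions: Bu4NF, THF, 0 °C (volatile product, kept in solution)
Reagents that add atoms: none
Why: Fluoride-mediated protodesilylation cleaves only the C(sp)–Si bond and leaves the ketone and the propargylic stereocentre untouched.

Step 4
Reactants: 6 prop-2-yn-1-ol
Product: 8 (2Z)-3-iodo-2-methylprop-2-en-1-ol, via alkenylmagnesium alkoxide 7 (not isolated)
Conditions: MeMgBr (2.5 equiv), CuI (10 mol%), THF, −10 °C → rt; I2, −10 °C; H2O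
Reagents that add atoms: methylmagnesium bromide, C[Mg]Br; iodine, II
Why: Copper-catalysed, alkoxide-directed anti-carbomagnesiation (Duboudin reaction) puts methyl on C12 and magnesium on C13 cis to the CH2O group through a five-membered chelate, and iodinolysis with retention gives the Z-iodide.

Step 5
Reactants: 5 (5R)-5-methylhept-6-yn-2-one; 8 (2Z)-3-iodo-2-methylprop-2-en-1-ol
Product: 9 (5R,8Z)-10-hydroxy-5,9-dimethyldec-8-en-6-yn-2-one
Conditions: PdCl2(PPh3)2 (3 mol%), CuI (6 mol%), Et3N, THF, rt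
Reagents that add atoms: none
Why: Sonogashira coupling forms C13–C14 with retention of the Z geometry and tolerates the free alcohol and the ketone.

Step 6
Reactants: 9 (5R,8Z)-10-hydroxy-5,9-dimethyldec-8-en-6-yn-2-one
Product: 10 (2Z,6R)-2,6-dimethyl-9-oxodec-2-en-4-ynal
Conditions: MnO2 (15 equiv), CH2Cl2, rt, dark; filtered and used at once
Reagents that add atoms: none
Why: MnO2 oxidises only the allylic alcohol without Z/E isomerisation, and the unreduced C14–C15 alkyne prevents the oxa-6π-electrocyclisation a 2Z,4Z-dienal would undergo.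

Step 7
Reactants: 11 3-bromoprop-1-yne
Product: 13 allenylboronic acid pinacol ester, via allenylmagnesium bromide 12 (not isolated)
Conditions: Mg, HgCl2 (1 mol%), Et2O, 0 °C; i-PrOB(pin), −78 °C → rt; 1 M HCl
Reagents that add atoms: 2-isopropoxy-4,4,5,5-tetramethyl-1,3,2-dioxaborolane, CC(C)OB1OC(C)(C)C(C)(C)O1
Why: Propargyl bromide gives the allenyl Grignard reagent, and borylation gives the allenylboronate as the thermodynamic isomer.

Step 8
Reactants: 10 (2Z,6R)-2,6-dimethyl-9-oxodec-2-en-4-ynal; 13 allenylboronic acid pinacol ester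
Product: 14 (5R,8Z,10R)-10-hydroxy-5,9-dimethyltridec-8-ene-6,12-diyn-2-one
Conditions: (R)-TRIP phosphoric acid (10 mol%), 4 Å MS, toluene, −20 °C; aq. NaHCO3
Reagents that add atoms: none
Why: Chiral-phosphoric-acid-catalysed allenylboration (SE2′ propargylation through a closed six-membered transition state) forms C10–C11 on the aldehyde only and sets C11 as R, the sense known for aryl and alkenyl aldehydes with the (R)-catalyst.

Step 9
Reactants: 14 (5R,8Z,10R)-10-hydroxy-5,9-dimethyltridec-8-ene-6,12-diyn-2-one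
Product: 15 (5R,8Z,10R)-10-[(tert-butyldimethylsilyl)oxy]-5,9-dimethyltridec-8-ene-6,12-diyn-2-one
Conditions: TBSOTf, 2,6-lutidine, CH2Cl2, −78 °C
Reagents that add atoms: tert-butyldimethylsilyl triflate, CC(C)(C)[Si](C)(C)OS(=O)(=O)C(F)(F)F
Why: Silylation of the secondary alcohol is much faster at −78 °C than enol silane formation at the methyl ketone.

Step 10
Reactants: 15 (5R,8Z,10R)-10-[(tert-butyldimethylsilyl)oxy]-5,9-dimethyltridec-8-ene-6,12-diyn-2-one; 16 (Z)-1,2-dichloroethene (5 equiv)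
Product: 17 (5R,8Z,10R,14Z)-10-[(tert-butyldimethylsilyl)oxy]-15-chloro-5,9-dimethylpentadeca-8,14-diene-6,12-diyn-2-one
Conditions: Pd(PPh3)4 (5 mol%), CuI (10 mol%), i-Pr2NH, THF, rt
Reagents that add atoms: none
Why: Sonogashira coupling with excess cis-dichloroethene stops after one substitution (the chloroenyne is far less reactive than the dichloride) and keeps the Z geometry, forming C7–C8.

Step 11
Reactants: 17 (5R,8Z,10R,14Z)-10-[(tert-butyldimethylsilyl)oxy]-15-chloro-5,9-dimethylpentadeca-8,14-diene-6,12-diyn-2-one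
Product: 18 2-(trimethylsilyloxy)-1-ene silyl enol ether of 17
Conditions: LiN(SiMe3)2 (1.1 equiv), Me3SiCl, Et3N, THF, −78 °C (in-situ trapping); used crude
Reagents that add atoms: chlorotrimethylsilane, C[Si](C)(C)Cl
Why: Kinetic deprotonation on the CH3 side with in-situ silylation gives the less substituted enol silane, and this amide base is too weak to eliminate HCl from the chloroenyne at −78 °C.

Step 12
Reactants: 19 3-bromophenol
Product: 20 (3-bromophenoxy)(tert-butyl)dimethylsilane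
Conditions: TBSCl, imidazole, DMF, rt
Reagents that add atoms: tert-butyldimethylsilyl chloride, CC(C)(C)[Si](C)(C)Cl
Why: Standard silylation protects the phenol for the organolithium step and is removed by fluoride at the end.

Step 13
Reactants: 20 (3-bromophenoxy)(tert-butyl)dimethylsilane
Product: 22 3-[(tert-butyldimethylsilyl)oxy]benzaldehyde, via aryllithium 21 (not isolated)
Conditions: n-BuLi, THF, −78 °C; DMF; H2O
Reagents that add atoms: N,N-dimethylformamide, CN(C)C=O
Why: Bromine–lithium exchange followed by formylation with DMF (Bouveault aldehyde synthesis) introduces C23.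

Step 14
Reactants: 23 (E)-but-2-ene
Product: 25 (E)-crotylboronic acid pinacol ester, via (E)-crotylpotassium 24 (not isolated)
Conditions: n-BuLi, KOt-Bu, THF, −78 → −50 °C; i-PrOB(pin), −78 °C; 1 M HCl
Reagents that add atoms: 2-isopropoxy-4,4,5,5-tetramethyl-1,3,2-dioxaborolane, CC(C)OB1OC(C)(C)C(C)(C)O1
Why: Schlosser metallation gives (E)-crotylpotassium, configurationally stable below −50 °C, and borylation keeps the E geometry.

Step 15
Reactants: 22 3-[(tert-butyldimethylsilyl)oxy]benzaldehyde; 25 (E)-crotylboronic acid pinacol ester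
Product: 26 (1R,2R)-1-{3-[(tert-butyldimethylsilyl)oxy]phenyl}-2-methylbut-3-en-1-ol
Conditions: (R)-TRIP phosphoric acid (5 mol%), toluene, −30 °C; aq. NaHCO3
Reagents that add atoms: none
Why: Chiral-phosphoric-acid-catalysed crotylboration through a closed chair transition state gives the anti product from the E-boronate and the 23R carbinol from the (R)-catalyst, so C22 and C23 are set together.

Step 16
Reactants: 26 (1R,2R)-1-{3-[(tert-butyldimethylsilyl)oxy]phenyl}-2-methylbut-3-en-1-ol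
Product: 27 tert-butyl{3-[(1R,2R)-1-[(tert-butyldimethylsilyl)oxy]-2-methylbut-3-en-1-yl]phenoxy}dimethylsilane
Conditions: TBSOTf, 2,6-lutidine, CH2Cl2, 0 °C
Reagents that add atoms: tert-butyldimethylsilyl triflate, CC(C)(C)[Si](C)(C)OS(=O)(=O)C(F)(F)F
Why: Silylation of the benzylic alcohol gives the non-chelating β-silyloxy group that the aldol step needs.

Step 17
Reactants: 27 tert-butyl{3-[(1R,2R)-1-[(tert-butyldimethylsilyl)oxy]-2-methylbut-3-en-1-yl]phenoxy}dimethylsilane
Product: 28 (2S,3R)-3-[(tert-butyldimethylsilyl)oxy]-3-{3-[(tert-butyldimethylsilyl)oxy]phenyl}-2-methylpropanal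
Conditions: OsO4 (2 mol%), NaIO4, 2,6-lutidine, dioxane/H2O, rt
Reagents that add atoms: sodium periodate (oxygen source through OsO4), [Na+].[O-]I(=O)(=O)=O
Why: Lemieux–Johnson oxidative cleavage of the terminal alkene gives the C21 aldehyde, and the lutidine buffer prevents epimerisation at C22.

Step 18
Reactants: 18 2-(trimethylsilyloxy)-1-ene silyl enol ether of 17; 28 (2S,3R)-3-[(tert-butyldimethylsilyl)oxy]-3-{3-[(tert-butyldimethylsilyl)oxy]phenyl}-2-methylpropanal
Product: 29 C6–C23 aldol adduct (19-ketone, 21-hydroxy; 11R,16R,21S,22R,23R)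
Conditions: BF3·OEt2, CH2Cl2, −78 °C
Reagents that add atoms: none
Why: In this BF3-mediated Mukaiyama aldol (open transition state), Felkin control by the α-methyl group and 1,3-anti induction by the β-silyloxy group reinforce each other for the anti aldehyde and set C21 syn to the C22 methyl and anti to the C23 oxygen.

Step 19
Reactants: 29 C6–C23 aldol adduct
Product: 30 C6–C23 syn-19,21-diol (11R,16R,19S,21S,22R,23R)
Conditions: Et2BOMe, NaBH4, THF/MeOH (4:1), −78 °C; MeOH co-evaporation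
Reagents that add atoms: none
Why: In the Narasaka–Prasad reduction the boron chelate of the β-hydroxy ketone takes external axial hydride to give the 1,3-syn diol, setting C19 as S.

Step 20
Reactants: 30 C6–C23 syn-19,21-diol
Product: 31 C6–C23 21-alcohol with 19-O-TBS (11R,16R,19S,21S,22R,23R)
Conditions: TBSOTf (1.05 equiv), 2,6-lutidine, CH2Cl2, −78 °C
Reagents that add atoms: tert-butyldimethylsilyl triflate, CC(C)(C)[Si](C)(C)OS(=O)(=O)C(F)(F)F
Why: The C19 hydroxyl lies between two methylene groups and is silylated much faster than the C21 hydroxyl, which is flanked by the C22 methine and the bulky benzylic silyl ether.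

Step 21
Reactants: 32 methyl 2-bromopropanoate
Product: 33 (1-methoxy-1-oxopropan-2-yl)triphenylphosphonium bromide
Conditions: PPh3, toluene, 80 °C
Reagents that add atoms: triphenylphosphine, c1ccc(cc1)P(c1ccccc1)c1ccccc1
Why: SN2 quaternisation of triphenylphosphine by the α-bromo ester gives the Wittig salt.

Step 22
Reactants: 33 (1-methoxy-1-oxopropan-2-yl)triphenylphosphonium bromide; 34 3-(trimethylsilyl)prop-2-ynal
Product: 36 methyl (2E)-2-methyl-5-(trimethylsilyl)pent-2-en-4-ynoate, via phosphorus ylide 35 (not isolated)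
Conditions: 1 M NaOH/CH2Cl2 (ylide, phases separated, dried); 34, CH2Cl2, 0 °C → rt
Reagents that add atoms: none
Why: Wittig olefination with the stabilised α-methyl ylide gives the E-trisubstituted enoate (C2=C3).

Step 23
Reactants: 36 methyl (2E)-2-methyl-5-(trimethylsilyl)pent-2-en-4-ynoate
Product: 37 (2E)-2-methylpent-2-en-4-ynoic acid
Conditions: LiOH, THF/MeOH/H2O, 0 °C → rt; 1 M HCl
Reagents that add atoms: water (as LiOH/H2O), O
Why: Hydroxide saponifies the methyl ester and removes the alkynyl TMS group in one operation.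

Step 24
Reactants: 31 C6–C23 21-alcohol with 19-O-TBS; 37 (2E)-2-methylpent-2-en-4-ynoic acid
Product: 39 open-chain C21 ester (21-O-[(2E)-2-methylpent-2-en-4-ynoyl] derivative of 31), via mixed anhydride 38 (not isolated)
Conditions: 37, 2,4,6-trichlorobenzoyl chloride, Et3N, toluene, rt; then 31, DMAP, rt → 40 °C
Reagents that add atoms: none
Why: In the Yamaguchi esterification DMAP attacks the less hindered enoyl carbonyl of the mixed anhydride, and the acylpyridinium acylates the only free hydroxyl (C21).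

Step 25
Reactants: 39 open-chain C21 ester
Product: 40 22-membered 4,8,14-triyne macrolactone (tetra-TBS)
Conditions: Pd(PPh3)4 (20 mol%), CuI (40 mol%), i-Pr2NH, degassed THF, 0.002 M, syringe-pump addition, 40 °C
Reagents that add atoms: none
Why: Ring-closing Sonogashira coupling closes the macrocycle at C5–C6: zerovalent palladium adds to the activated Z-chloroenyne with retention and couples with the copper acetylide of the ynenoate under high dilution.

Step 26
Reactants: 40 22-membered 4,8,14-triyne macrolactone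
Product: 41 tetra-TBS ether of the target
Conditions: Zn dust activated with Cu(OAc)2 and AgNO3 (Zn(Cu/Ag)), MeOH/H2O/dioxane, rt, dark
Reagents that add atoms: none
Why: Boland reduction (surface electron transfer then cis protonation) reduces only conjugated triple bonds, so the three enyne/dienyne alkynes become the 4Z, 8Z and 14Z olefins while the existing alkenes are untouched.

Step 27
Reactants: 41 tetra-TBS ether of the target
Product: 42 CNP0073615.1
Conditions: HF·pyridine, pyridine, THF, 0 °C → rt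
Reagents that add atoms: none
Why: Buffered fluoride removes the three alkyl and the aryl silyl ethers under weakly acidic conditions that avoid acyl migration from C21 to the freed C19 or C23 hydroxyls and polyene isomerisation.

## Compound list

1 | ethynyltri(propan-2-yl)silane (acetylene carrying a TIPS protecting group) | C#C[Si](C(C)C)(C(C)C)C(C)C | starting material
2 | (bromoethynyl)tri(propan-2-yl)silane | BrC#C[Si](C(C)C)(C(C)C)C(C)C | intermediate
3 | hex-5-en-2-one | CC(=O)CCC=C | starting material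
4 | (5R)-5-methyl-7-[tri(propan-2-yl)silyl]hept-6-yn-2-one | CC(C)[Si](C(C)C)(C(C)C)C#C[C@H](C)CCC(C)=O | intermediate
5 | (5R)-5-methylhept-6-yn-2-one | C#C[C@H](C)CCC(C)=O | intermediate
6 | prop-2-yn-1-ol | C#CCO | starting material
7 | bromomagnesium (2Z)-3-(bromomagnesio)-2-methylprop-2-en-1-olate | Br[Mg]OC/C(C)=C\[Mg]Br | intermediate
8 | (2Z)-3-iodo-2-methylprop-2-en-1-ol | OC/C(C)=C\I | intermediate
9 | (5R,8Z)-10-hydroxy-5,9-dimethyldec-8-en-6-yn-2-one | OC/C(C)=C\C#C[C@H](C)CCC(C)=O | intermediate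
10 | (2Z,6R)-2,6-dimethyl-9-oxodec-2-en-4-ynal | O=C/C(C)=C\C#C[C@H](C)CCC(C)=O | intermediate
11 | 3-bromoprop-1-yne | C#CCBr | starting material
12 | propa-1,2-dien-1-ylmagnesium bromide | C=C=C[Mg]Br | intermediate
13 | 4,4,5,5-tetramethyl-2-(propa-1,2-dien-1-yl)-1,3,2-dioxaborolane | C=C=CB1OC(C)(C)C(C)(C)O1 | intermediate
14 | (5R,8Z,10R)-10-hydroxy-5,9-dimethyltridec-8-ene-6,12-diyn-2-one | C#CC[C@@H](O)/C(C)=C\C#C[C@H](C)CCC(C)=O | intermediate
15 | (5R,8Z,10R)-10-[(tert-butyldimethylsilyl)oxy]-5,9-dimethyltridec-8-ene-6,12-diyn-2-one | C#CC[C@@H](O[Si](C)(C)C(C)(C)C)/C(C)=C\C#C[C@H](C)CCC(C)=O | intermediate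
16 | (Z)-1,2-dichloroethene | Cl/C=C\Cl | starting material
17 | (5R,8Z,10R,14Z)-10-[(tert-butyldimethylsilyl)oxy]-15-chloro-5,9-dimethylpentadeca-8,14-diene-6,12-diyn-2-one | Cl/C=C\C#CC[C@@H](O[Si](C)(C)C(C)(C)C)/C(C)=C\C#C[C@H](C)CCC(C)=O | intermediate
18 | tert-butyl{[(1Z,6R,7Z,11R)-1-chloro-7,11-dimethyl-14-(trimethylsilyloxy)pentadeca-1,7,14-triene-3,9-diyn-6-yl]oxy}dimethylsilane | Cl/C=C\C#CC[C@@H](O[Si](C)(C)C(C)(C)C)/C(C)=C\C#C[C@H](C)CCC(=C)O[Si](C)(C)C | intermediate
19 | 3-bromophenol | Oc1cccc(Br)c1 | starting material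
20 | (3-bromophenoxy)(tert-butyl)dimethylsilane | Brc1cccc(O[Si](C)(C)C(C)(C)C)c1 | intermediate
21 | {3-[(tert-butyldimethylsilyl)oxy]phenyl}lithium | [Li]c1cccc(O[Si](C)(C)C(C)(C)C)c1 | intermediate
22 | 3-[(tert-butyldimethylsilyl)oxy]benzaldehyde | O=Cc1cccc(O[Si](C)(C)C(C)(C)C)c1 | intermediate
23 | (E)-but-2-ene | C/C=C/C | starting material
24 | (E)-but-2-en-1-ylpotassium | C/C=C/C[K] | intermediate
25 | 2-[(E)-but-2-en-1-yl]-4,4,5,5-tetramethyl-1,3,2-dioxaborolane | C/C=C/CB1OC(C)(C)C(C)(C)O1 | intermediate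
26 | (1R,2R)-1-{3-[(tert-butyldimethylsilyl)oxy]phenyl}-2-methylbut-3-en-1-ol | C=C[C@@H](C)[C@@H](O)c1cccc(O[Si](C)(C)C(C)(C)C)c1 | intermediate
27 | tert-butyl{3-[(1R,2R)-1-[(tert-butyldimethylsilyl)oxy]-2-methylbut-3-en-1-yl]phenoxy}dimethylsilane | C=C[C@@H](C)[C@@H](O[Si](C)(C)C(C)(C)C)c1cccc(O[Si](C)(C)C(C)(C)C)c1 | intermediate
28 | (2S,3R)-3-[(tert-butyldimethylsilyl)oxy]-3-{3-[(tert-butyldimethylsilyl)oxy]phenyl}-2-methylpropanal | O=C[C@@H](C)[C@@H](O[Si](C)(C)C(C)(C)C)c1cccc(O[Si](C)(C)C(C)(C)C)c1 | intermediate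
29 | C6–C23 aldol adduct: (6Z)-6-chloro-6-ene, 8-yne, 11-OTBS, (12Z)-12-methyl-12-ene, 14-yne, 16-methyl, 19-ketone, 21-OH, 22-methyl, 23-OTBS, 23-(3-TBSO-phenyl); 11R,16R,21S,22R,23R | Cl/C=C\C#CC[C@@H](O[Si](C)(C)C(C)(C)C)/C(C)=C\C#C[C@H](C)CCC(=O)C[C@H](O)[C@@H](C)[C@@H](O[Si](C)(C)C(C)(C)C)c1cccc(O[Si](C)(C)C(C)(C)C)c1 | intermediate
30 | C6–C23 syn-19,21-diol (as 29 with 19-OH in place of the ketone); 11R,16R,19S,21S,22R,23R | Cl/C=C\C#CC[C@@H](O[Si](C)(C)C(C)(C)C)/C(C)=C\C#C[C@H](C)CC[C@H](O)C[C@H](O)[C@@H](C)[C@@H](O[Si](C)(C)C(C)(C)C)c1cccc(O[Si](C)(C)C(C)(C)C)c1 | intermediate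
31 | C6–C23 21-alcohol (as 30 with 19-OTBS); 11R,16R,19S,21S,22R,23R | Cl/C=C\C#CC[C@@H](O[Si](C)(C)C(C)(C)C)/C(C)=C\C#C[C@H](C)CC[C@H](O[Si](C)(C)C(C)(C)C)C[C@H](O)[C@@H](C)[C@@H](O[Si](C)(C)C(C)(C)C)c1cccc(O[Si](C)(C)C(C)(C)C)c1 | intermediate
32 | methyl 2-bromopropanoate (racemic) | COC(=O)C(C)Br | starting material
33 | (1-methoxy-1-oxopropan-2-yl)triphenylphosphonium bromide | COC(=O)C(C)[P+](c1ccccc1)(c1ccccc1)c1ccccc1.[Br-] | intermediate
34 | 3-(trimethylsilyl)prop-2-ynal | O=CC#C[Si](C)(C)C | starting material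
35 | methyl 2-(triphenyl-λ5-phosphanylidene)propanoate | COC(=O)C(C)=P(c1ccccc1)(c1ccccc1)c1ccccc1 | intermediate
36 | methyl (2E)-2-methyl-5-(trimethylsilyl)pent-2-en-4-ynoate | COC(=O)/C(C)=C/C#C[Si](C)(C)C | intermediate
37 | (2E)-2-methylpent-2-en-4-ynoic acid | OC(=O)/C(C)=C/C#C | intermediate
38 | (2E)-2-methylpent-2-en-4-ynoic 2,4,6-trichlorobenzoic anhydride | O=C(OC(=O)/C(C)=C/C#C)c1c(Cl)cc(Cl)cc1Cl | intermediate
39 | open-chain ester: 31 acylated at O21 by (2E)-2-methylpent-2-en-4-ynoyl (C1–C5); 11R,16R,19S,21S,22R,23R | Cl/C=C\C#CC[C@@H](O[Si](C)(C)C(C)(C)C)/C(C)=C\C#C[C@H](C)CC[C@H](O[Si](C)(C)C(C)(C)C)C[C@H](OC(=O)/C(C)=C/C#C)[C@@H](C)[C@@H](O[Si](C)(C)C(C)(C)C)c1cccc(O[Si](C)(C)C(C)(C)C)c1 | intermediate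
40 | 22-membered macrolactone, (2E,6Z,12Z)-triene-4,8,14-triyne, 11,19,23-tris-OTBS, aryl OTBS; 11R,16R,19S,21S,22R,23R | C/C1=C/C#C[C@H](C)CC[C@H](O[Si](C)(C)C(C)(C)C)C[C@@H]([C@@H](C)[C@@H](O[Si](C)(C)C(C)(C)C)c2cccc(O[Si](C)(C)C(C)(C)C)c2)OC(=O)/C(C)=C/C#C/C=C\C#CC[C@H]1O[Si](C)(C)C(C)(C)C | intermediate
41 | tetra-TBS ether of the target, (2E,4Z,6Z,8Z,12Z,14Z); 11R,16R,19S,21S,22R,23R | C/C1=C/C=C\[C@H](C)CC[C@H](O[Si](C)(C)C(C)(C)C)C[C@@H]([C@@H](C)[C@@H](O[Si](C)(C)C(C)(C)C)c2cccc(O[Si](C)(C)C(C)(C)C)c2)OC(=O)/C(C)=C/C=C\C=C/C=C\C[C@H]1O[Si](C)(C)C(C)(C)C | intermediate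
42 | CNP0073615.1, (2E,4Z,6Z,8Z,12Z,14Z)-macrolactone; 11R,16R,19S,21S,22S,23R | C/C1=C/C=C\[C@H](C)CC[C@H](O)C[C@@H]([C@@H](C)[C@@H](O)c2cccc(O)c2)OC(=O)/C(C)=C/C=C\C=C/C=C\C[C@H]1O | target

## Step count and risk

Total step count: 27.
Longest linear sequence: 16 steps (steps 1, 2, 3, 5, 6, 8, 9, 10, 11, 18, 19, 20, 24, 25, 26, 27).

Three steps most likely to fail:

**Step 2 (the proposed new hydroalkynylation).** Risks are chain walking to the β-position, anti-Markovnikov addition, ketone hydrosilylation and low ee with a weakly binding ketone. The fallback uses known chemistry only, sets out from 3 and comes back at 5.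
- 3 is ketalised (ethylene glycol, TsOH, benzene, reflux) to 2-(but-3-en-1-yl)-2-methyl-1,3-dioxolane F1.
- Cross-metathesis with (E)-1,4-dibromobut-2-ene (second-generation Grubbs catalyst, CH2Cl2, 40 °C) gives 2-[(3E)-5-bromopent-3-en-1-yl]-2-methyl-1,3-dioxolane F2.
- Copper-catalysed asymmetric SN2′ allylic alkylation (MeMgBr, CuBr·SMe2, the Taniaphos enantiomer that gives R, CH2Cl2, −75 °C) gives 2-methyl-2-[(3R)-3-methylpent-4-en-1-yl]-1,3-dioxolane F3.
- Ozonolysis (O3, CH2Cl2, −78 °C; PPh3) gives (2R)-2-methyl-4-(2-methyl-1,3-dioxolan-2-yl)butanal F4.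
- Ohira–Bestmann homologation (dimethyl (1-diazo-2-oxopropyl)phosphonate, K2CO3, MeOH) gives 2-methyl-2-[(3R)-3-methylpent-4-yn-1-yl]-1,3-dioxolane F5.
- PPTS in acetone/H2O releases the ketone, giving 5.

**Step 25 (ring-closing Sonogashira at a vinyl chloride).** Oxidative addition is slow under high dilution, and alkyne homocoupling or oligomerisation can compete. The fallback closes the ring at the C21–O bond instead; it sets out from 31 (with acid 37) and comes back at 40.
- 31 and 37 are coupled intermolecularly at C5–C6 (Pd(PPh3)4, CuI, i-Pr2NH, THF, rt, 0.1 M) to the C1–C23 triyne seco acid F6.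
- Yamaguchi macrolactonisation (2,4,6-trichlorobenzoyl chloride, Et3N, THF; slow addition to DMAP in toluene, 0.001 M, 60 °C) gives 40.

**Step 26 (three semi-reductions on the macrocycle).** Risks are incomplete reduction of the hindered C14–C15 alkyne, over-reduction, and thermal electrocyclisation of the new tetraene. The fallback reduces in the open chain in two stages and then lactonises; it sets out from 31 (with acid 37) and comes back at 41.
- Zn(Cu/Ag) in MeOH/H2O reduces the two alkynes of 31 to the (6Z,8Z,12Z,14Z)-6-chloro tetraene alcohol F7.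
- Sonogashira coupling of this chlorodiene with 37 (PdCl2(PhCN)2, CuI, piperidine, rt) gives the 4-yne seco acid F8.
- A second Zn(Cu/Ag) reduction of the single, doubly conjugated alkyne gives the (2E,4Z,6Z,8Z,12Z,14Z)-hexaene seco acid F9.
- Shiina macrolactonisation (2-methyl-6-nitrobenzoic anhydride, DMAP, CH2Cl2, 0.001 M, rt) gives 41.

## Further compounds

F1 | step 2 | 2-(but-3-en-1-yl)-2-methyl-1,3-dioxolane | C=CCCC1(C)OCCO1
F2 | step 2 | 2-[(3E)-5-bromopent-3-en-1-yl]-2-methyl-1,3-dioxolane | BrC/C=C/CCC1(C)OCCO1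
F3 | step 2 | 2-methyl-2-[(3R)-3-methylpent-4-en-1-yl]-1,3-dioxolane | C=C[C@H](C)CCC1(C)OCCO1
F4 | step 2 | (2R)-2-methyl-4-(2-methyl-1,3-dioxolan-2-yl)butanal | O=C[C@H](C)CCC1(C)OCCO1
F5 | step 2 | 2-methyl-2-[(3R)-3-methylpent-4-yn-1-yl]-1,3-dioxolane | C#C[C@H](C)CCC1(C)OCCO1
F6 | step 25 | C1–C23 (2E,6Z,12Z)-triene-4,8,14-triyne seco acid, 21-OH free, 11,19,23-tris-OTBS, aryl OTBS | OC(=O)/C(C)=C/C#C/C=C\C#CC[C@@H](O[Si](C)(C)C(C)(C)C)/C(C)=C\C#C[C@H](C)CC[C@H](O[Si](C)(C)C(C)(C)C)C[C@H](O)[C@@H](C)[C@@H](O[Si](C)(C)C(C)(C)C)c1cccc(O[Si](C)(C)C(C)(C)C)c1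
F7 | step 26 | C6–C23 (6Z,8Z,12Z,14Z)-6-chloro tetraene 21-alcohol, 11,19,23-tris-OTBS, aryl OTBS | Cl/C=C\C=C/C[C@@H](O[Si](C)(C)C(C)(C)C)/C(C)=C\C=C/[C@H](C)CC[C@H](O[Si](C)(C)C(C)(C)C)C[C@H](O)[C@@H](C)[C@@H](O[Si](C)(C)C(C)(C)C)c1cccc(O[Si](C)(C)C(C)(C)C)c1
F8 | step 26 | C1–C23 (2E,6Z,8Z,12Z,14Z)-pentaene-4-yne seco acid, 21-OH free, silyl ethers as in F7 | OC(=O)/C(C)=C/C#C/C=C\C=C/C[C@@H](O[Si](C)(C)C(C)(C)C)/C(C)=C\C=C/[C@H](C)CC[C@H](O[Si](C)(C)C(C)(C)C)C[C@H](O)[C@@H](C)[C@@H](O[Si](C)(C)C(C)(C)C)c1cccc(O[Si](C)(C)C(C)(C)C)c1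
F9 | step 26 | C1–C23 (2E,4Z,6Z,8Z,12Z,14Z)-hexaene seco acid, 21-OH free, silyl ethers as in F7 | OC(=O)/C(C)=C/C=C\C=C/C=C\C[C@@H](O[Si](C)(C)C(C)(C)C)/C(C)=C\C=C/[C@H](C)CC[C@H](O[Si](C)(C)C(C)(C)C)C[C@H](O)[C@@H](C)[C@@H](O[Si](C)(C)C(C)(C)C)c1cccc(O[Si](C)(C)C(C)(C)C)c1
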